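**Plan**

1. Cuts: in half A (cyclopentanol OH cis to isopropenyl) the bond from the exocyclic vinylic CH of the tetrahydropyran to the first CH2 of the central CH2CH2 unit, together with ring bond C4–C5 of that tetrahydropyran; the same pair of cuts in half B (OH trans to both neighbours). This leaves 1,2-bis(pinacolboryl)ethane and two iodo propargyl ethers, each traced back (C2–isopropenyl bond, epoxide, ring alkene) to one cyclopentenyl carbinol.
2. Enabling feature: each tetrahydropyran (O1, C2 to C6) carries its exocyclic C=CH on C5, between C6H2–O1 and C4H2. So O1–C6–C5≡CH is a propargyl ether and C4 can bear iodide; in an alkynylboronate complex C5 is alkylated by C4 while the boron-bound CH2 moves to the terminal alkyne carbon anti to C4, i.e. cis to C6, the Z geometry of both alkenes.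
3. Forward order: anti-allylboration adduct, cyclopentene (ring-closing metathesis), divergent epoxidation and cuprate opening to the two cyclopentanols, tetrahydropyran of half B (first boronate cascade on the C2 diboronate), tetrahydropyran of half A with union of the halves (second cascade), protodeboronation, desilylation.
4. Stereochemistry: cyclopentane C5 and tetrahydropyran C2 from one catalytic asymmetric anti-allylboration; cyclopentane C1 and C2 from face-selective epoxidation (anti by sterics for half B, hydroxyl-directed syn for half A) and invertive opening by isopropenyl cuprate, plus a Mitsunobu inversion at C1 in half A; both alkene geometries from the anti 1,2-metallate shift followed by stereoretentive protodeboronation.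

Key step: step 21

Remark (assumption): locants are tetrahydropyran O1, C2 (bears the cyclopentyl group), C3, C4, C5 (exocyclic alkene), C6, and cyclopentane C1 (oxygen), C2 (isopropenyl), C5 (side chain); compounds 1, 2, 5, 8, 11 and 24 are taken as purchasable; the SMILES in the compound list are authoritative for configuration.

**Route**

Step 1
Reactants: 1 pent-4-enal; 2 vinylmagnesium bromide
Product: 3 hepta-1,6-dien-3-ol (racemic)
Conditions: THF, −78 to 0 °C; aq. NH4Cl
Reagents that add atoms: none
Why: Grignard 1,2-addition to the aldehyde; the carbinol centre is left racemic because step 2 erases it.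

Step 2
Reactants: 3 hepta-1,6-dien-3-ol
Product: 4 (E)-hepta-2,6-dienylboronic acid pinacol ester
Conditions: B2pin2, [Pd(MeCN)4](BF4)2 (5 mol %), DMSO/MeOH, 50 °C
Reagents that add atoms: bis(pinacolato)diboron, CC1(C)OB(OC1(C)C)B1OC(C)(C)C(C)(C)O1
Why: Palladium-catalysed borylation of an allylic alcohol through a π-allylpalladium intermediate should convert both enantiomers of 3 into the same linear (E)-allylboronate, so no stereocentre remains.

Step 3
Reactants: 4 (E)-hepta-2,6-dienylboronic acid pinacol ester; 5 3-[(tert-butyldimethylsilyl)oxy]propanal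
Product: 6 (3R,4S)-1-[(tert-butyldimethylsilyl)oxy]-4-ethenyloct-7-en-3-ol
Conditions: (S)-TRIP (chiral BINOL-derived phosphoric acid, 5 mol %), 4 Å molecular sieves, toluene, −30 °C; aqueous work-up
Reagents that add atoms: none
Why: Chiral phosphoric acid-catalysed allylboration through a closed chair transition state, in which the (E)-γ-substituted boronate gives the anti adduct and the acid enantiomer is the one that directs the allyl group to the Si face of the aldehyde, which sets C3 (R) and C4 (S) together.

Step 4
Reactants: 6 (3R,4S)-1-[(tert-butyldimethylsilyl)oxy]-4-ethenyloct-7-en-3-ol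
Product: 7 (1R)-3-[(tert-butyldimethylsilyl)oxy]-1-[(1S)-cyclopent-2-en-1-yl]propan-1-ol
Conditions: second-generation Grubbs catalyst RuCl2(=CHPh)(PCy3)(H2IMes) (2 mol %), CH2Cl2, 40 °C
Reagents that add atoms: none
Why: Ring-closing metathesis of the 1,6-diene closes the cyclopentene with loss of ethene and leaves both stereocentres untouched.

Step 5
Reactants: 7 cyclopentenyl carbinol; 8 (3-bromoprop-1-yn-1-yl)trimethylsilane
Product: 9 3-(trimethylsilyl)prop-2-yn-1-yl ether of 7
Conditions: NaH, THF, 0 °C; then 8, Bu4NI (cat.), 0 °C to rt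
Reagents that add atoms: none
Why: Williamson etherification of the sodium alkoxide with the reactive propargylic bromide, the C-silyl group masking the alkyne C–H for the organometallic step 7.

Step 6
Reactants: 9 silylpropargyl ether
Product: 10 epoxide of 9 with the oxygen anti to the side chain
Conditions: mCPBA, NaHCO3, CH2Cl2, 0 °C
Reagents that add atoms: mCPBA, OOC(=O)c1cccc(Cl)c1
Why: Prilezhaev epoxidation of the only nucleophilic alkene, the peracid approaching the ring face anti to the branched allylic substituent, which sets both epoxide carbons.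

Step 7
Reactants: 10 anti epoxide; 11 isopropenylmagnesium bromide
Product: 12 half-B cyclopentanol (1S,2S,5S), OH trans to isopropenyl and trans to the side chain
Conditions: CuI (10 mol %), THF, −30 to 0 °C; aq. NH4Cl
Reagents that add atoms: none
Why: Copper-catalysed SN2 opening of the epoxide at the carbon remote from the side chain with inversion, which places isopropenyl trans to the new hydroxyl and sets cyclopentane C2.

Step 8
Reactants: 12 half-B cyclopentanol
Product: 13 half-B diol with terminal alkyne
Conditions: Bu4NF (2.5 equiv), THF, 0 °C to rt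
Reagents that add atoms: none
Why: Fluoride cleaves the alkynyl C–Si bond and the primary silyl ether in one operation, the secondary hydroxyl being free already.

Step 9
Reactants: 13 half-B diol
Product: 14 half-B primary iodide
Conditions: PPh3, I2, imidazole, CH2Cl2, 0 °C
Reagents that add atoms: iodine, II
Why: Appel-type iodination (Garegg–Samuelsson conditions) is selective for the primary over the hindered secondary hydroxyl and touches no stereocentre.

Step 10
Reactants: 14 half-B primary iodide
Product: 15 half-B iodo alkyne tert-butyldimethylsilyl ether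
Conditions: TBSOTf, 2,6-lutidine, CH2Cl2, −78 to 0 °C
Reagents that add atoms: tert-butyldimethylsilyl trifluoromethanesulfonate, CC(C)(C)[Si](C)(C)OS(=O)(=O)C(F)(F)F
Why: Silylation of the hindered secondary alcohol with a silyl triflate and a non-nucleophilic base removes the only O–H before the lithiation of step 19.

Step 11
Reactants: 7 cyclopentenyl carbinol
Product: 16 epoxy alcohol with the epoxide oxygen syn to the side chain
Conditions: VO(acac)2 (5 mol %), t-BuOOH, CH2Cl2, 0 °C to rt
Reagents that add atoms: tert-butyl hydroperoxide, CC(C)(C)OO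
Why: Vanadium-catalysed hydroxyl-directed epoxidation, in which the vanadate ester of the homoallylic alcohol delivers oxygen to the ring face syn to the side chain and so sets both epoxide carbons.

Step 12
Reactants: 16 syn epoxy alcohol; 8 (3-bromoprop-1-yn-1-yl)trimethylsilane
Product: 17 3-(trimethylsilyl)prop-2-yn-1-yl ether of 16
Conditions: NaH, THF, 0 °C; then 8, Bu4NI (cat.), 0 °C to rt
Reagents that add atoms: none
Why: Williamson etherification; the alkoxide cannot open the epoxide because it sits on the same face as the epoxide oxygen.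

Step 13
Reactants: 17 syn epoxide ether; 11 isopropenylmagnesium bromide
Product: 18 cyclopentanol (1R,2R,5S), OH trans to isopropenyl and cis to the side chain
Conditions: CuI (10 mol %), THF, −30 to 0 °C; aq. NH4Cl
Reagents that add atoms: none
Why: Copper-catalysed SN2 opening at the epoxide carbon remote from the side chain with inversion sets cyclopentane C2 with isopropenyl trans to the side chain.

Step 14
Reactants: 18 cyclopentanol (1R,2R,5S)
Product: 19 4-nitrobenzoate with inverted C1
Conditions: PPh3, DIAD, 4-nitrobenzoic acid, toluene, 0 °C to rt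
Reagents that add atoms: 4-nitrobenzoic acid, OC(=O)c1ccc(cc1)[N+](=O)[O-]
Why: Mitsunobu reaction, in which SN2 displacement of the oxyphosphonium by the carboxylate inverts C1 and puts the C1 oxygen cis to isopropenyl and trans to the side chain (half A).

Step 15
Reactants: 19 4-nitrobenzoate
Product: 20 half-A cyclopentanol (1S,2R,5S) with terminal alkyne
Conditions: K2CO3, MeOH, rt
Reagents that add atoms: none
Why: Carbonate-mediated methanolysis removes the ester and the alkynyl silyl group in one operation without touching the primary silyl ether or any stereocentre.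

Step 16
Reactants: 20 half-A cyclopentanol
Product: 21 half-A diol
Conditions: Bu4NF, THF, 0 °C to rt
Reagents that add atoms: none
Why: Fluoride desilylation of the primary silyl ether.

Step 17
Reactants: 21 half-A diol
Product: 22 half-A primary iodide
Conditions: PPh3, I2, imidazole, CH2Cl2, 0 °C
Reagents that add atoms: iodine, II
Why: Appel-type iodination (Garegg–Samuelsson conditions), selective for the primary hydroxyl.

Step 18
Reactants: 22 half-A primary iodide
Product: 23 half-A iodo alkyne tert-butyldimethylsilyl ether
Conditions: TBSOTf, 2,6-lutidine, CH2Cl2, −78 to 0 °C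
Reagents that add atoms: tert-butyldimethylsilyl trifluoromethanesulfonate, CC(C)(C)[Si](C)(C)OS(=O)(=O)C(F)(F)F
Why: Silylation of the hindered secondary alcohol with a silyl triflate removes the only O–H before the lithiation of step 21.

Step 19
Reactants: 15 half-B iodo alkyne silyl ether; 24 1,2-bis(4,4,5,5-tetramethyl-1,3,2-dioxaborolan-2-yl)ethane
Product: 27 half-B (Z)-alkylidene tetrahydropyran diboronate, via lithium acetylide 25 (not isolated), via alkynylboronate complex 26 (not isolated)
Conditions: LiN(iPr)2, THF, −78 °C; then 24 (3 equiv), −78 °C to rt, then 50 °C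
Reagents that add atoms: none
Why: Proposed new method: acetylide 25 adds to one boron of the excess diboronate to give the tetracoordinate complex 26, in which the inner alkyne carbon (C5) displaces the tethered primary iodide (6-exo-tet) while the CH2CH2Bpin group shifts from boron to the alkyne terminus anti to the new C4–C5 bond, so that the tetrahydropyran, the alkenyl boronate with the chain cis to C6 and the C2 handle should arise together; the closest known reaction type is the alkylation-induced 1,2-migration of lithium alkynyl(trialkyl)borates (also used intramolecularly to make alkylidenecycloalkanes) and the electrophile-triggered 1,2-metallate shifts of pinacol boronate complexes, and mono-complexation is secured by the excess of 24.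

Step 20
Reactants: 27 half-B diboronate
Product: 28 half-B homoallylic pinacol boronate with (Z) alkene
Conditions: AgF, THF/MeOH/H2O, rt to 40 °C, dark
Reagents that add atoms: none
Why: Silver-mediated protodeboronation of an alkenyl pinacol boronate (boron-to-silver transmetalation, then protonolysis) should replace the alkenyl boron by hydrogen with retention, which fixes the Z alkene and leaves the primary alkyl boronate untouched.

Step 21
Reactants: 23 half-A iodo alkyne silyl ether; 28 half-B homoallylic pinacol boronate
Product: 31 coupled bis(silyl ether) with Bpin on the half-A vinylic carbon, via lithium acetylide 29 (not isolated), via alkynylboronate complex 30 (not isolated)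
Conditions: LiN(iPr)2, THF, −78 °C; then 28 (1.1 equiv), −78 °C to rt, then 50 °C
Reagents that add atoms: none
Why: Proposed new method: acetylide 29 adds to the boron of 28 to give the tetracoordinate alkynylboronate 30, whose alkyne, made electron-rich by the anionic boron, attacks the tethered primary iodide through its inner carbon C5 while the boron-bound CH2 of the half-B fragment shifts to the alkyne terminus in a concerted 1,2-metallate rearrangement, so that one event should form ring bond C4–C5, the bond that joins the two halves and the exocyclic alkene. The closest known reaction type is the alkylation-induced 1,2-migration of lithium alkynyl(trialkyl)borates (including cyclising variants that give alkylidenecycloalkanes) and the electrophile-induced 1,2-shifts of alkynyl and alkenyl pinacol boronate complexes; new here is a pinacol boronate complex that reacts with an unactivated alkyl iodide to close an oxygen heterocycle. The tetrahydropyran closes by a 6-exo-tet SN2 at C4, the former alkyne becoming the exocyclic double bond. No stereocentre is formed; the alkene geometry follows from the anti course of the shift (the migrating carbon enters anti to the new C4–C5 bond), which places the CH2CH2 chain cis to C6 and boron cis to C4, i.e. the Z alkene after stereoretentive protodeboronation. The step needs migration of the right carbon, secured because the pinacol oxygens do not migrate and the alkyl group is the only carbon ligand besides the alkynyl group; it needs reaction through the boronate and not by direct acetylide alkylation, secured because the free acetylide cannot reach its own iodide (a seven-membered cycloalkyne would result) and intermolecular alkylation is slow in THF, so that even a reversibly formed complex is funnelled to product; and it needs the propargylic ether to stay, which it should as a poor leaving group without Lewis acid.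

Step 22
Reactants: 31 coupled alkenyl boronate
Product: 32 bis(tert-butyldimethylsilyl) ether of the target
Conditions: AgF, THF/MeOH/H2O, rt to 40 °C, dark
Reagents that add atoms: none
Why: Silver-mediated protodeboronation of the alkenyl pinacol boronate with retention should give the second Z trisubstituted alkene.

Step 23
Reactants: 32 bis(silyl ether)
Product: 33 CNP0267443.2 (target)
Conditions: Bu4NF (excess), THF, rt to 50 °C
Reagents that add atoms: none
Why: Fluoride desilylation of both secondary silyl ethers, which affects no stereocentre and no alkene.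

**Compound list**

1 | pent-4-enal | C=CCCC=O | starting material
2 | vinylmagnesium bromide | C=C[Mg]Br | starting material
3 | hepta-1,6-dien-3-ol (racemic) | C=CCCC(O)C=C | intermediate
4 | 2-[(2E)-hepta-2,6-dien-1-yl]-4,4,5,5-tetramethyl-1,3,2-dioxaborolane | C=CCC/C=C/CB1OC(C)(C)C(C)(C)O1 | intermediate
5 | 3-[(tert-butyldimethylsilyl)oxy]propanal | O=CCCO[Si](C)(C)C(C)(C)C | starting material
6 | (3R,4S)-1-[(tert-butyldimethylsilyl)oxy]-4-ethenyloct-7-en-3-ol | C=CCC[C@H]([C@H](O)CCO[Si](C)(C)C(C)(C)C)C=C | intermediate
7 | (1R)-3-[(tert-butyldimethylsilyl)oxy]-1-[(1S)-cyclopent-2-en-1-yl]propan-1-ol | C1C[C@H]([C@H](O)CCO[Si](C)(C)C(C)(C)C)C=C1 | intermediate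
8 | (3-bromoprop-1-yn-1-yl)trimethylsilane | C[Si](C)(C)C#CCBr | starting material
9 | 3-(trimethylsilyl)prop-2-yn-1-yl ether of 7 (side-chain carbon R, ring carbon S) | C1C[C@H]([C@H](OCC#C[Si](C)(C)C)CCO[Si](C)(C)C(C)(C)C)C=C1 | intermediate
10 | epoxide of 9, oxygen anti to the side chain, (1R,2R,5S)-2-substituted 6-oxabicyclo[3.1.0]hexane | C1C[C@@H]2O[C@@H]2[C@H]1[C@H](OCC#C[Si](C)(C)C)CCO[Si](C)(C)C(C)(C)C | intermediate
11 | isopropenylmagnesium bromide | CC(=C)[Mg]Br | starting material
12 | (1S,2S,5S)-5-[(1R)-3-[(tert-butyldimethylsilyl)oxy]-1-{[3-(trimethylsilyl)prop-2-yn-1-yl]oxy}propyl]-2-(prop-1-en-2-yl)cyclopentan-1-ol | CC(C)(C)[Si](C)(C)OCC[C@@H](OCC#C[Si](C)(C)C)[C@H]1CC[C@@H](C(=C)C)[C@@H]1O | intermediate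
13 | (1S,2S,5S)-5-[(1R)-3-hydroxy-1-(prop-2-yn-1-yloxy)propyl]-2-(prop-1-en-2-yl)cyclopentan-1-ol | OCC[C@@H](OCC#C)[C@H]1CC[C@@H](C(=C)C)[C@@H]1O | intermediate
14 | (1S,2S,5S)-5-[(1R)-3-iodo-1-(prop-2-yn-1-yloxy)propyl]-2-(prop-1-en-2-yl)cyclopentan-1-ol | ICC[C@@H](OCC#C)[C@H]1CC[C@@H](C(=C)C)[C@@H]1O | intermediate
15 | tert-butyldimethylsilyl ether of 14 (half-B iodo alkyne) | ICC[C@@H](OCC#C)[C@H]1CC[C@@H](C(=C)C)[C@@H]1O[Si](C)(C)C(C)(C)C | intermediate
16 | epoxy alcohol from 7, epoxide oxygen syn to the side chain, (1S,2R,5R)-6-oxabicyclo[3.1.0]hexan-2-yl carbinol (carbinol R) | C1C[C@H]2O[C@H]2[C@H]1[C@H](O)CCO[Si](C)(C)C(C)(C)C | intermediate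
17 | 3-(trimethylsilyl)prop-2-yn-1-yl ether of 16 | C1C[C@H]2O[C@H]2[C@H]1[C@H](OCC#C[Si](C)(C)C)CCO[Si](C)(C)C(C)(C)C | intermediate
18 | (1R,2R,5S)-5-[(1R)-3-[(tert-butyldimethylsilyl)oxy]-1-{[3-(trimethylsilyl)prop-2-yn-1-yl]oxy}propyl]-2-(prop-1-en-2-yl)cyclopentan-1-ol | CC(C)(C)[Si](C)(C)OCC[C@@H](OCC#C[Si](C)(C)C)[C@H]1CC[C@H](C(=C)C)[C@H]1O | intermediate
19 | 4-nitrobenzoate of the C1 epimer of 18 (ester oxygen cis to isopropenyl, trans to the side chain) | CC(C)(C)[Si](C)(C)OCC[C@@H](OCC#C[Si](C)(C)C)[C@H]1CC[C@H](C(=C)C)[C@@H]1OC(=O)c2ccc(cc2)[N+](=O)[O-] | intermediate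
20 | (1S,2R,5S)-5-[(1R)-3-[(tert-butyldimethylsilyl)oxy]-1-(prop-2-yn-1-yloxy)propyl]-2-(prop-1-en-2-yl)cyclopentan-1-ol | CC(C)(C)[Si](C)(C)OCC[C@@H](OCC#C)[C@H]1CC[C@H](C(=C)C)[C@@H]1O | intermediate
21 | (1S,2R,5S)-5-[(1R)-3-hydroxy-1-(prop-2-yn-1-yloxy)propyl]-2-(prop-1-en-2-yl)cyclopentan-1-ol | OCC[C@@H](OCC#C)[C@H]1CC[C@H](C(=C)C)[C@@H]1O | intermediate
22 | (1S,2R,5S)-5-[(1R)-3-iodo-1-(prop-2-yn-1-yloxy)propyl]-2-(prop-1-en-2-yl)cyclopentan-1-ol | ICC[C@@H](OCC#C)[C@H]1CC[C@H](C(=C)C)[C@@H]1O | intermediate
23 | tert-butyldimethylsilyl ether of 22 (half-A iodo alkyne) | ICC[C@@H](OCC#C)[C@H]1CC[C@H](C(=C)C)[C@@H]1O[Si](C)(C)C(C)(C)C | intermediate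
24 | 1,2-bis(4,4,5,5-tetramethyl-1,3,2-dioxaborolan-2-yl)ethane | CC1(C)OB(CCB2OC(C)(C)C(C)(C)O2)OC1(C)C | starting material
25 | lithium acetylide of 15 | [Li]C#CCO[C@H](CCI)[C@H]1CC[C@@H](C(=C)C)[C@@H]1O[Si](C)(C)C(C)(C)C | intermediate
26 | lithium alkynylboronate complex from 25 and 24 | [Li+].CC1(C)O[B-](CCB2OC(C)(C)C(C)(C)O2)(C#CCO[C@H](CCI)[C@H]3CC[C@@H](C(=C)C)[C@@H]3O[Si](C)(C)C(C)(C)C)OC1(C)C | intermediate
27 | half-B tetrahydropyran with exocyclic alkene carbon bearing Bpin (cis to ring C4) and a CH2CH2Bpin chain (cis to ring C6); cyclopentyl silyl ether | CC1(C)OB(CC/C(B2OC(C)(C)C(C)(C)O2)=C3/CC[C@H]([C@H]4CC[C@@H](C(=C)C)[C@@H]4O[Si](C)(C)C(C)(C)C)OC3)OC1(C)C | intermediate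
28 | half-B homoallylic pinacol boronate, (Z) alkene (27 with H in place of the alkenyl Bpin) | CC1(C)OB(CC/C=C2/CC[C@H]([C@H]3CC[C@@H](C(=C)C)[C@@H]3O[Si](C)(C)C(C)(C)C)OC2)OC1(C)C | intermediate
29 | lithium acetylide of 23 | [Li]C#CCO[C@H](CCI)[C@H]1CC[C@H](C(=C)C)[C@@H]1O[Si](C)(C)C(C)(C)C | intermediate
30 | lithium alkynylboronate complex from 29 and 28 | [Li+].CC1(C)O[B-](CC/C=C2/CC[C@H]([C@H]3CC[C@@H](C(=C)C)[C@@H]3O[Si](C)(C)C(C)(C)C)OC2)(C#CCO[C@H](CCI)[C@H]4CC[C@H](C(=C)C)[C@@H]4O[Si](C)(C)C(C)(C)C)OC1(C)C | intermediate
31 | coupled bis(silyl ether) with Bpin on the half-A vinylic carbon (boron cis to ring C4, chain cis to ring C6; half-B alkene Z) | C=C(C)[C@H]1CC[C@H]([C@H]2CC/C(=C(/CC/C=C3/CC[C@H]([C@H]4CC[C@@H](C(=C)C)[C@@H]4O[Si](C)(C)C(C)(C)C)OC3)B5OC(C)(C)C(C)(C)O5)CO2)[C@H]1O[Si](C)(C)C(C)(C)C | intermediate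
32 | bis(tert-butyldimethylsilyl) ether of the target | C=C(C)[C@H]1CC[C@H]([C@H]2CC/C(=C/CC/C=C3/CC[C@H]([C@H]4CC[C@@H](C(=C)C)[C@@H]4O[Si](C)(C)C(C)(C)C)OC3)CO2)[C@H]1O[Si](C)(C)C(C)(C)C | intermediate
33 | CNP0267443.2 | C=C(C)[C@H]1CC[C@H]([C@H]2CC/C(=C/CC/C=C3/CC[C@H]([C@H]4CC[C@@H](C(=C)C)[C@@H]4O)OC3)CO2)[C@H]1O | target

**Step count and risks**

Total steps: 23. Longest linear sequence: 15 steps (1–4, 11–18, 21–23).

Steps most likely to fail:

Step 21 (Proposed new method). The boronate complex may be too weak a nucleophile for the primary iodide, or may dissociate so that acetylide oligomerisation competes; a stepwise course would erode the alkene geometry. Fallback in known chemistry, setting out from 23, using 28 and returning at 32: copper-catalysed borylative cyclisation of 23 (CuCl, Xantphos, B2pin2, KOt-Bu, THF; syn borylcupration of the terminal alkyne, then ring closure of the alkenylcopper on the iodide) should give the half-A (E)-alkenylboronate F1 with boron cis to C4. Iododeboronation with retention (NaOH, then I2) gives the half-A (E)-alkenyl iodide F2. Lithium–iodine exchange (t-BuLi, −78 °C) gives the half-A alkenyllithium F3, which adds to 28 to give the lithium alkenyl(alkyl)boronate complex F4. I2 followed by NaOMe (Zweifel olefination: anti 1,2-shift, then anti elimination, i.e. inversion at the alkenyl carbon) puts the incoming CH2 trans to C4 and gives 32 directly, so step 22 is bypassed.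

Step 19 (Proposed new method). Besides the reactivity limits named for step 21, both boron atoms of the C2 linchpin may react, giving the symmetrical half-B dimer. Fallback in known chemistry, setting out from 15, using 24 and returning at 28: the same copper-catalysed borylative cyclisation of 15 gives the half-B (E)-alkenylboronate F5. Iododeboronation with retention gives the half-B (E)-alkenyl iodide F6. Lithium–iodine exchange gives the half-B alkenyllithium F7, which adds to excess 24 to give the lithium alkenylboronate complex F8. I2 followed by NaOMe (Zweifel olefination with inversion) transfers the CH2CH2Bpin group trans to C4 and gives 28.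

Step 22. Boron-to-silver transmetalation may be slow at the fully substituted alkenyl carbon, and forcing may start desilylation or alkene isomerisation; step 20 shares this risk. Fallback setting out from 31 and returning at 32: oxidative removal of the pinacol ligand (NaIO4, NH4OAc, acetone/H2O) gives the alkenylboronic acid F9, whose C–B bond is then cleaved with retention by direct protonolysis (AcOH, THF, 60 °C) to give 32.

Further compounds
F1 | step 21 | half-A (E)-alkenylboronate, boron cis to ring C4 | C=C(C)[C@H]1CC[C@H]([C@H]2CC/C(=C\B3OC(C)(C)C(C)(C)O3)CO2)[C@H]1O[Si](C)(C)C(C)(C)C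
F2 | step 21 | half-A (E)-alkenyl iodide | C=C(C)[C@H]1CC[C@H]([C@H]2CC/C(=C\I)CO2)[C@H]1O[Si](C)(C)C(C)(C)C
F3 | step 21 | half-A alkenyllithium | C=C(C)[C@H]1CC[C@H]([C@H]2CC/C(=C\[Li])CO2)[C@H]1O[Si](C)(C)C(C)(C)C
F4 | step 21 | lithium alkenyl(alkyl)boronate complex from F3 and 28 | [Li+].C=C(C)[C@H]1CC[C@H]([C@H]2CC/C(=C\[B-]3(CC/C=C4/CC[C@H]([C@H]5CC[C@@H](C(=C)C)[C@@H]5O[Si](C)(C)C(C)(C)C)OC4)OC(C)(C)C(C)(C)O3)CO2)[C@H]1O[Si](C)(C)C(C)(C)C
F5 | step 19 | half-B (E)-alkenylboronate, boron cis to ring C4 | CC1(C)OB(\C=C2/CC[C@H]([C@H]3CC[C@@H](C(=C)C)[C@@H]3O[Si](C)(C)C(C)(C)C)OC2)OC1(C)C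
F6 | step 19 | half-B (E)-alkenyl iodide | I\C=C1/CC[C@H]([C@H]2CC[C@@H](C(=C)C)[C@@H]2O[Si](C)(C)C(C)(C)C)OC1
F7 | step 19 | half-B alkenyllithium | [Li]\C=C1/CC[C@H]([C@H]2CC[C@@H](C(=C)C)[C@@H]2O[Si](C)(C)C(C)(C)C)OC1
F8 | step 19 | lithium alkenylboronate complex from F7 and 24 | [Li+].CC1(C)OB(CC[B-]2(\C=C3/CC[C@H]([C@H]4CC[C@@H](C(=C)C)[C@@H]4O[Si](C)(C)C(C)(C)C)OC3)OC(C)(C)C(C)(C)O2)OC1(C)C
F9 | step 22 | alkenylboronic acid from 31 | C=C(C)[C@H]1CC[C@H]([C@H]2CC/C(=C(/CC/C=C3/CC[C@H]([C@H]4CC[C@@H](C(=C)C)[C@@H]4O[Si](C)(C)C(C)(C)C)OC3)B(O)O)CO2)[C@H]1O[Si](C)(C)C(C)(C)C
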